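**Plan**

- Locants, used for every intermediate: C1 methyl-bearing ring-fusion carbon, C2 angelate carbinol, C3 CH2, C4 C(OH)(i-Pr), C5 ring-fusion CH, C6 anisoate carbinol, C7 CH2, C8(CH3)=C9H, C10 CH2. Ring A = C1–C5 (five-membered), ring B = C1, C5–C10 (seven-membered); β = face of the C1 methyl, α = the other face.
- Retrosynthesis: the two ester C–O bonds (C2–O angeloyl, C6–O anisoyl) are cut first, then the C8–CH3 bond (back to a C8 ketone), then the ring-fusion bond C1–C5, which is traced back to a C1–C6 bond of a decalin, and last the C4–isopropyl bond and the oxygens at C4, C5 and C6.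
- Enabling feature: quaternary C1 carries the methyl group and lies between oxygenated C2 and C5, C5 is bonded to oxygenated C6, and C6 and C8 are functionalised 1,3 across ring B. Returning C1 from C5 to C6 turns ring A plus ring B into the two cyclohexanes of the Wieland–Miescher ketone, whose carbonyls are C2 and C8.
- Forward: both six-membered rings come with the starting enone. C4 is oxidised and isopropylated, C5=C6 is cis-dihydroxylated and C5 is mesylated. One 1,2-shift of C1 from C6 to C5 then contracts one cyclohexane to ring A and expands the other to ring B. C6 reduction, the C8 methyl alkene and the two acylations follow.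
- Stereochemistry: C1 from the (R)-ketone; C2 by hydride attack anti to the methyl; C4 by axial organocerium addition; C5 by inversion of a β-mesylate (placed by β-face osmylation) during the shift; C6 by reduction directed by the C4 hydroxyl.

Key step: step 9

Remark on the chemistry: the given configuration is read as the trans-fused skeleton with the C1 methyl, the C2 oxygen and the C4 hydroxyl on the β face and C5–H, the C6 oxygen and the isopropyl group on the α face.

**Route**

Step 1
Reactants: 1 (R)-Wieland–Miescher ketone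
Product: 2 hydroxy enone with C2 β-OH [(4aR,5R)-5-hydroxy-4a-methyl-4,4a,5,6,7,8-hexahydronaphthalen-2(3H)-one]
Conditions: NaBH4 (0.3 equiv), EtOH, −10 °C
Reagents that add atoms: none
Why: Chemoselective borohydride reduction of the saturated C2 ketone beside the less electrophilic C8 enone carbonyl, with hydride entering anti to the angular C1 methyl so that the C2 hydroxyl is β (cis to the methyl).

Step 2
Reactants: 2 hydroxy enone
Product: 3 decalin with C5=C6 alkene, C8 1,3-dioxolane and free C2 β-OH
Conditions: ethylene glycol, p-TsOH·H2O (cat.), benzene, reflux (Dean–Stark)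
Reagents that add atoms: ethylene glycol, OCCO
Why: Deconjugative ketalisation of the enone through its dienol moves the alkene from C6=C7 to C5=C6, as in the classical conversion of steroidal 4-en-3-ones into 5-ene 3-ketals, and the secondary alcohol is inert.

Step 3
Reactants: 3 ketal alcohol
Product: 4 C2 β-tert-butyldimethylsilyl ether of 3
Conditions: TBSOTf, 2,6-lutidine, CH2Cl2, 0 °C
Reagents that add atoms: tert-butyldimethylsilyl triflate, CC(C)(C)[Si](C)(C)OS(=O)(=O)C(F)(F)F
Why: Silyl triflate silylation of the hindered neopentyl-type secondary alcohol under lutidine buffering, which the dioxolane and the alkene tolerate.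

Step 4
Reactants: 4 silyl ether
Product: 5 5-en-4-one (C4 ketone conjugated with C5=C6) with C8 dioxolane and C2 β-OTBS
Conditions: Rh2(cap)4 (cap = caprolactamate, 1 mol %), t-BuOOH (70% aq.), ClCH2CH2Cl, 40 °C
Reagents that add atoms: tert-butyl hydroperoxide, CC(C)(C)OO
Why: Dirhodium-catalysed allylic C–H oxidation turns the allylic C4 methylene into the enone, as in the oxidation of 5-ene steroid 3-ketals to 5-en-7-ones, while the other allylic methylene C7 is neopentylic to the dioxolane carbon and inductively deactivated.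

Step 5
Reactants: 5 enone, 6 isopropylmagnesium chloride
Product: 8 C4 tertiary allylic alcohol (4β-OH/4α-i-Pr) with C5=C6 and C8 dioxolane and C2 β-OTBS, via isopropylcerium dichloride 7 (not isolated)
Conditions: CeCl3 (dried), 6, THF, −78 °C; then 5, −78 → 0 °C
Reagents that add atoms: isopropylmagnesium chloride 6, CC(C)[Mg]Cl
Why: Organocerium 1,2-addition (suppressing enolisation, conjugate addition and β-hydride reduction) in which the nucleophile enters C4 axially from the α face, away from the pseudoaxial C1 methyl, so that the hydroxyl is β and the isopropyl group α.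

Step 6
Reactants: 8 tertiary allylic alcohol
Product: 9 C4 benzyloxymethyl (BOM) ether of 8
Conditions: BOMCl, i-Pr2NEt, n-Bu4NI (cat.), ClCH2CH2Cl, 60 °C
Reagents that add atoms: benzyl chloromethyl ether, ClCOCc1ccccc1
Why: Alkylation of the tertiary alcohol by the highly electrophilic chloromethyl ether under amine base (acetal-type etherification) gives an ether that cannot migrate to a neighbouring alkoxide and is later removable by hydrogenolysis.

Step 7
Reactants: 9 BOM ether
Product: 10 cis-decalin 5β,6β-diol (C4 β-OBOM, C2 β-OTBS, C8 dioxolane)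
Conditions: OsO4 (10 mol %), NMO, MeSO2NH2, acetone/H2O (4:1), rt → 40 °C
Reagents that add atoms: osmium tetroxide (catalytic oxygen carrier), O=[Os](=O)(=O)=O; N-methylmorpholine N-oxide, C[N+]1([O-])CCOCC1; water, O
Why: Upjohn dihydroxylation by suprafacial [3+2] addition of OsO4 is expected on the β face, because the α face is closed by the pseudoaxial C4 isopropyl group and the axial dioxolane oxygen while the in-plane C4 alkoxy group does not shield, so both new hydroxyls are cis to the C1 methyl.

Step 8
Reactants: 10 diol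
Product: 11 C5 β-mesylate with free tertiary C6 β-OH
Conditions: MsCl, Et3N, CH2Cl2, −20 → 0 °C
Reagents that add atoms: methanesulfonyl chloride, CS(=O)(=O)Cl
Why: Sulfene-type mesylation takes place at the only secondary hydroxyl (C5), the tertiary ring-fusion C6 hydroxyl being too hindered to be sulfonylated.

Step 9
Reactants: 11 hydroxy mesylate
Product: 13 trans-fused hydroazulen-6-one (C2 β-OTBS, C4 β-OBOM/α-i-Pr, C5 α-H, C8 dioxolane), via potassium C6-alkoxide 12 (not isolated)
Conditions: KOt-Bu (1.1 equiv), THF/t-BuOH (5:1), 0 °C → rt; pH 7 buffer quench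
Reagents that add atoms: none
Why: KOt-Bu converts the tertiary C6 hydroxyl into alkoxide 12, whose oxygen lone pair drives the C6–C1 σ bond onto C5 while the mesylate departs, so that C1 migrates with retention, C5 is inverted and C6 becomes the carbonyl carbon. The closest known reaction type is the base-induced pinacol-type (semipinacol) rearrangement of decalin-1,2-diol monosulfonates to hydroazulenones. Neither ring is made by a conventional ring-closing bond formation: ring A (C1–C5) results from contraction of the carbocycle C1–C2–C3–C4–C5–C6 by extrusion of C6, and ring B (C1, C5–C10) from one-carbon expansion of the dioxolane-bearing cyclohexane by insertion of C5 between C1 and C6, both in one suprafacial 1,2-shift. The single new stereocentre C5 is fixed by the stereospecific backside displacement of the β-mesylate, which leaves C5–H α and hence trans to the C1 methyl. The step requires migration of C6–C1 and not of C6–C7 or C4–C3: in the chair that carries the mesylate equatorial, C6–C1 is antiperiplanar to the C5–O bond, and this chair avoids the syn-axial isopropyl/C7 and methyl/mesylate contacts of the other chair and lets the potassium ion sit between the three syn-axial oxygens at C2, C4 and C6. The C4 oxygen is an acetal ether that can neither act as an alkoxide donor for a C3 shift nor be transferred to the C6 alkoxide as a silyl group could, and epoxide formation is excluded because the C6 oxygen and the C5 mesylate are cis.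

Step 10
Reactants: 13 hydroazulenone
Product: 15 C4 β-hydroxy C6 ketone (C2 β-OTBS, C8 dioxolane), via C4 hemiformal 14 (not isolated)
Conditions: H2 (1 atm), Pd(OH)2/C, EtOAc, rt; concentration from MeOH
Reagents that add atoms: none
Why: Hydrogenolysis of the benzylic C–O bond gives a hemiformal that loses formaldehyde, under neutral conditions that leave the ketone, the dioxolane and the silyl ether untouched and give no opportunity for retro-aldol cleavage.

Step 11
Reactants: 15 β-hydroxy ketone
Product: 16 4β,6α-diol (C2 β-OTBS, C8 dioxolane)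
Conditions: Me4NBH(OAc)3, MeCN/AcOH (1:1), −30 °C
Reagents that add atoms: none
Why: Evans–Saksena reduction in which the C4 hydroxyl replaces an acetate on boron and the hydride is delivered internally to the β face of the C6 carbonyl, giving the 1,3-anti diol, that is the C6 α-alcohol with C6–H β and trans to C5–H.

Step 12
Reactants: 16 diol, 17 p-anisoyl chloride
Product: 18 C6 α-(4-methoxybenzoate) with free C4 β-OH
Conditions: 17, Et3N, DMAP (cat.), CH2Cl2, rt → 40 °C
Reagents that add atoms: p-anisoyl chloride 17, COc1ccc(cc1)C(Cl)=O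
Why: DMAP-catalysed acylation esterifies the secondary C6 hydroxyl, while the tertiary C4 hydroxyl does not react.

Step 13
Reactants: 18 hydroxy anisoate
Product: 19 C4 triethylsilyl ether of 18
Conditions: TESOTf, 2,6-lutidine, CH2Cl2, −40 → 0 °C
Reagents that add atoms: triethylsilyl triflate, CC[Si](CC)(CC)OS(=O)(=O)C(F)(F)F
Why: Silyl triflate silylation of the tertiary alcohol, tolerated by the dioxolane, ensures that no alkoxide can form next to the anisoate in the later base step and that no hemiketal can form with the C8 ketone once it is unveiled.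

Step 14
Reactants: 19 silyl ether
Product: 20 C8 ketone (C2 β-OTBS, C4 β-OTES, C6 α-anisoate)
Conditions: PPTS (cat.), acetone/H2O (10:1), 50 °C
Reagents that add atoms: water, O
Why: Mild acid-catalysed transketalisation and hydrolysis of the dioxolane should spare the hindered secondary TBS and tertiary TES ethers, and a β-acyloxy ketone does not eliminate under weak acid.

Step 15
Reactants: 20 ketone
Product: 22 C8–C9 enol triflate, via potassium enolate 21 (not isolated)
Conditions: KHMDS, THF, −78 °C; then PhNTf2, −78 → −20 °C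
Reagents that add atoms: N-phenylbis(trifluoromethanesulfonimide), O=S(=O)(N(c1ccccc1)S(=O)(=O)C(F)(F)F)C(F)(F)F
Why: Kinetic deprotonation by the bulky amide base is expected at the less hindered C9 methylene, remote from the acyloxy-bearing C6, and O-sulfonylation of the enolate fixes the alkene at C8=C9 (regioselective enol triflate formation).

Step 16
Reactants: 22 enol triflate
Product: 23 C8-methyl 8-ene (C2 β-OTBS, C4 β-OTES, C6 α-anisoate)
Conditions: MeZnCl, Pd(PPh3)4 (5 mol %), THF, 50 °C
Reagents that add atoms: methylzinc chloride, C[Zn]Cl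
Why: Negishi cross-coupling (oxidative addition of zerovalent palladium into the vinyl triflate, transmetalation from zinc, reductive elimination) installs the C8 methyl group without moving the alkene, and esters and silyl ethers are inert.

Step 17
Reactants: 23 bis-silyl ether
Product: 24 C2,C4-diol C6-anisoate
Conditions: HF·pyridine, pyridine/THF, 0 °C → rt
Reagents that add atoms: none
Why: Buffered fluoride desilylation removes the tertiary TES and the hindered secondary TBS ether without acyl migration or alkene isomerisation.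

Step 18
Reactants: 24 diol, 25 angelic acid
Product: 27 target CNP0204191.1, via angelic 2,4,6-trichlorobenzoic anhydride 26 (not isolated)
Conditions: 25, 2,4,6-trichlorobenzoyl chloride, Et3N, toluene, rt; then 24, 80 °C
Reagents that add atoms: angelic acid 25, C/C=C(/C)C(O)=O
Why: Yamaguchi-type esterification through the mixed anhydride, run without a nucleophilic catalyst so that the (Z)-alkene does not isomerise to the tiglate, acylates only the secondary C2 hydroxyl, the tertiary C4 hydroxyl being inert.

**Compound list**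

1 | (R)-Wieland–Miescher ketone, (8aR)-8a-methyl-3,4,8,8a-tetrahydronaphthalene-1,6(2H,7H)-dione | C[C@@]12CCC(=O)C=C1CCCC2=O | starting material
2 | hydroxy enone, (4aR,5R)-5-hydroxy-4a-methyl-4,4a,5,6,7,8-hexahydronaphthalen-2(3H)-one (C2 β-OH) | C[C@@]12CCC(=O)C=C1CCC[C@H]2O | intermediate
3 | decalin with C5=C6, C8 1,3-dioxolane, C2 β-OH | C[C@@]12CCC3(OCCO3)CC1=CCC[C@H]2O | intermediate
4 | C2 β-OTBS ether of 3 | C[C@@]12CCC3(OCCO3)CC1=CCC[C@H]2O[Si](C)(C)C(C)(C)C | intermediate
5 | 5-en-4-one, C8 dioxolane, C2 β-OTBS | C[C@@]12CCC3(OCCO3)CC1=CC(=O)C[C@H]2O[Si](C)(C)C(C)(C)C | intermediate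
6 | isopropylmagnesium chloride | CC(C)[Mg]Cl | starting material
7 | isopropylcerium dichloride | CC(C)[Ce](Cl)Cl | intermediate
8 | C4 tertiary allylic alcohol (4β-OH, 4α-i-Pr), C5=C6, C8 dioxolane, C2 β-OTBS | C[C@@]12CCC3(OCCO3)CC1=C[C@](O)(C(C)C)C[C@H]2O[Si](C)(C)C(C)(C)C | intermediate
9 | C4 β-O-benzyloxymethyl ether of 8 | C[C@@]12CCC3(OCCO3)CC1=C[C@](OCOCc4ccccc4)(C(C)C)C[C@H]2O[Si](C)(C)C(C)(C)C | intermediate
10 | cis-decalin 5β,6β-diol (C4 β-OBOM, α-i-Pr; C2 β-OTBS; C8 dioxolane) | C[C@@]12CCC3(OCCO3)C[C@]1(O)[C@@H](O)[C@](OCOCc4ccccc4)(C(C)C)C[C@H]2O[Si](C)(C)C(C)(C)C | intermediate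
11 | C5 β-mesylate, C6 β-OH (rearrangement precursor) | C[C@@]12CCC3(OCCO3)C[C@]1(O)[C@@H](OS(C)(=O)=O)[C@](OCOCc4ccccc4)(C(C)C)C[C@H]2O[Si](C)(C)C(C)(C)C | intermediate
12 | potassium C6-alkoxide of 11 | C[C@@]12CCC3(OCCO3)C[C@]1([O-])[C@@H](OS(C)(=O)=O)[C@](OCOCc4ccccc4)(C(C)C)C[C@H]2O[Si](C)(C)C(C)(C)C.[K+] | intermediate
13 | trans-fused hydroazulen-6-one (C2 β-OTBS; C4 β-OBOM, α-i-Pr; C5 α-H; C8 dioxolane) | CC(C)(C)[Si](C)(C)O[C@@H]1C[C@@](OCOCc4ccccc4)(C(C)C)[C@@H]2C(=O)CC3(OCCO3)CC[C@]21C | intermediate
14 | C4 O-(hydroxymethyl) hemiformal of 15 | CC(C)(C)[Si](C)(C)O[C@@H]1C[C@@](OCO)(C(C)C)[C@@H]2C(=O)CC3(OCCO3)CC[C@]21C | intermediate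
15 | C4 β-hydroxy C6 ketone (C2 β-OTBS, C8 dioxolane) | CC(C)(C)[Si](C)(C)O[C@@H]1C[C@@](O)(C(C)C)[C@@H]2C(=O)CC3(OCCO3)CC[C@]21C | intermediate
16 | 4β,6α-diol (C2 β-OTBS, C8 dioxolane) | CC(C)(C)[Si](C)(C)O[C@@H]1C[C@@](O)(C(C)C)[C@@H]2[C@@H](O)CC3(OCCO3)CC[C@]21C | intermediate
17 | p-anisoyl chloride (4-methoxybenzoyl chloride) | COc1ccc(cc1)C(Cl)=O | starting material
18 | C6 α-(4-methoxybenzoate), free C4 β-OH | CC(C)(C)[Si](C)(C)O[C@@H]1C[C@@](O)(C(C)C)[C@@H]2[C@@H](OC(=O)c4ccc(OC)cc4)CC3(OCCO3)CC[C@]21C | intermediate
19 | C4 β-OTES ether of 18 | CC(C)(C)[Si](C)(C)O[C@@H]1C[C@@](O[Si](CC)(CC)CC)(C(C)C)[C@@H]2[C@@H](OC(=O)c4ccc(OC)cc4)CC3(OCCO3)CC[C@]21C | intermediate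
20 | C8 ketone (C2 β-OTBS, C4 β-OTES, C6 α-anisoate) | CC(C)(C)[Si](C)(C)O[C@@H]1C[C@@](O[Si](CC)(CC)CC)(C(C)C)[C@@H]2[C@@H](OC(=O)c3ccc(OC)cc3)CC(=O)CC[C@]21C | intermediate
21 | potassium C8(O)=C9 enolate of 20 | CC(C)(C)[Si](C)(C)O[C@@H]1C[C@@](O[Si](CC)(CC)CC)(C(C)C)[C@@H]2[C@@H](OC(=O)c3ccc(OC)cc3)CC([O-])=CC[C@]21C.[K+] | intermediate
22 | C8–C9 enol triflate | CC(C)(C)[Si](C)(C)O[C@@H]1C[C@@](O[Si](CC)(CC)CC)(C(C)C)[C@@H]2[C@@H](OC(=O)c3ccc(OC)cc3)CC(OS(=O)(=O)C(F)(F)F)=CC[C@]21C | intermediate
23 | C8-methyl 8-ene (C2 β-OTBS, C4 β-OTES, C6 α-anisoate) | CC(C)(C)[Si](C)(C)O[C@@H]1C[C@@](O[Si](CC)(CC)CC)(C(C)C)[C@@H]2[C@@H](OC(=O)c3ccc(OC)cc3)CC(C)=CC[C@]21C | intermediate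
24 | C2 β,C4 β-diol C6 α-anisoate | O[C@@H]1C[C@@](O)(C(C)C)[C@@H]2[C@@H](OC(=O)c3ccc(OC)cc3)CC(C)=CC[C@]21C | intermediate
25 | angelic acid, (Z)-2-methylbut-2-enoic acid | C/C=C(/C)C(O)=O | starting material
26 | angelic 2,4,6-trichlorobenzoic mixed anhydride | C/C=C(/C)C(=O)OC(=O)c1c(Cl)cc(Cl)cc1Cl | intermediate
27 | CNP0204191.1 (C2 β-angelate, C4 β-OH/α-i-Pr, C5 α-H, C6 α-anisoate, C8-methyl 8-ene) | C/C=C(/C)C(=O)O[C@@H]1C[C@@](O)(C(C)C)[C@@H]2[C@@H](OC(=O)c3ccc(OC)cc3)CC(C)=CC[C@]21C | target

**Step count and risks**

Total step count: 18. Longest linear sequence: 18 steps from 1 (the route is fully linear; 6, 17 and 25 enter in steps 5, 12 and 18).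

Steps most likely to fail:

1. Step 7, poor facial selectivity of the osmylation. If osmium adds anti to the angular methyl instead of anti to the isopropyl group, the α-diol forms and the later shift would give the wrong ring fusion. The fallback inverts the stereochemical logic instead of tuning the oxidant. It sets out from 9, which is submitted to Woodward cis-hydroxylation (I2, AgOAc, AcOH, then wet AcOH). The iodonium ion forms on the accessible α face, acetate opens it from the β face, and the acetoxonium ion that follows places both oxygens on the β face. The resulting C5 β-acetate C6 β-alcohol F1 is methanolysed (K2CO3, MeOH), and the route is rejoined at 10.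

2. Step 9, migration of the wrong bond or base damage to the product. The chair with an axial mesylate would let C6–C7 migrate, and excess alkoxide could enolise the new ketone, causing C5 epimerisation, β-elimination of the dioxolane, or silyl transfer from the C2 oxygen. The fallback changes the mode of activation from a free potassium alkoxide to an aluminium alkoxide. It sets out from 11, which is treated with Et3Al in CH2Cl2 at −78 → 0 °C. The aluminium bound to the C6 oxygen assists departure of the gauche, equatorial mesylate in a non-basic medium (organoaluminium-promoted pinacol-type rearrangement of β-mesyloxy alcohols). This gives 13 directly, where the route is rejoined; the fallback makes no new compound (entry F0).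

3. Step 15, deprotonation at C7 instead of C9. The C7 enolate would expel the C6 anisoate by β-elimination and destroy the C6 stereocentre. The fallback postpones the anisoylation until the alkene is in place. It sets out from 16:
   - Both hydroxyls are silylated (TESOTf, 2,6-lutidine) to the C4,C6-bis(triethylsilyl) ether F2.
   - The dioxolane is removed (PdCl2(MeCN)2, acetone, or PPTS in wet acetone) to give the C8 ketone F3.
   - Because a β-silyloxy group is a poor leaving group, KHMDS/PhNTf2 should give the C8–C9 enol triflate F4 without elimination, and MeZnCl/Pd(PPh3)4 then gives the C8-methyl alkene F5.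
   - The secondary C6 silyl ether is cleaved selectively (PPTS, MeOH, 0 °C) to the C6 α-alcohol F6, which is acylated with 17 (Et3N, DMAP), and the route is rejoined at 23.

**Further compounds**

F1 | step 7 | C5 β-acetate C6 β-alcohol (C4 β-OBOM, C2 β-OTBS, C8 dioxolane) | C[C@@]12CCC3(OCCO3)C[C@]1(O)[C@@H](OC(C)=O)[C@](OCOCc4ccccc4)(C(C)C)C[C@H]2O[Si](C)(C)C(C)(C)C
F0 | step 9 | none | none
F2 | step 15 | C4,C6-bis(triethylsilyl) ether of diol 16 (C2 β-OTBS, C8 dioxolane) | CC(C)(C)[Si](C)(C)O[C@@H]1C[C@@](O[Si](CC)(CC)CC)(C(C)C)[C@@H]2[C@@H](O[Si](CC)(CC)CC)CC3(OCCO3)CC[C@]21C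
F3 | step 15 | C8 ketone with C4 and C6 OTES, C2 OTBS | CC(C)(C)[Si](C)(C)O[C@@H]1C[C@@](O[Si](CC)(CC)CC)(C(C)C)[C@@H]2[C@@H](O[Si](CC)(CC)CC)CC(=O)CC[C@]21C
F4 | step 15 | C8–C9 enol triflate with C4 and C6 OTES, C2 OTBS | CC(C)(C)[Si](C)(C)O[C@@H]1C[C@@](O[Si](CC)(CC)CC)(C(C)C)[C@@H]2[C@@H](O[Si](CC)(CC)CC)CC(OS(=O)(=O)C(F)(F)F)=CC[C@]21C
F5 | step 15 | C8-methyl 8-ene with C4 and C6 OTES, C2 OTBS | CC(C)(C)[Si](C)(C)O[C@@H]1C[C@@](O[Si](CC)(CC)CC)(C(C)C)[C@@H]2[C@@H](O[Si](CC)(CC)CC)CC(C)=CC[C@]21C
F6 | step 15 | C6 α-alcohol of the C8-methyl 8-ene (C4 β-OTES, C2 β-OTBS) | CC(C)(C)[Si](C)(C)O[C@@H]1C[C@@](O[Si](CC)(CC)CC)(C(C)C)[C@@H]2[C@@H](O)CC(C)=CC[C@]21C
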